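**Retrosynthetic overview**

1. Last comes O-formylation of the C15 allylic alcohol; the C12–C13 bond of the side chain comes from a B-alkyl Suzuki–Miyaura coupling of a vinyl group on C9 with (E)-3-iodobut-2-en-1-ol.
2. The C1=C10 alkene comes from its C1=C2 isomer by a metal-hydride alkene walk run in the same flask as the cycloaddition; the C1=C2 isomer is a Diels–Alder retron.
3. Key disconnection, C3–C4 together with C5–C10: ring A is a cyclohexene in which quaternary C4 (CH3, CO2CH3) sits next to C5–H with CO2CH3 cis to C6. C4–C5 is therefore a masked (Z)-2-methyl enoate, C3 and C10 are the 1,4-ends of a diene C3=C2–C1=C10, and C5/C10 are joined by the four ring-B carbons C6–C9, the tether of a 1,7,9-decatriene. Rings A and B close together from an open chain.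
4. The open chain: (Z)-enoate by Still–Gennari olefination, C5/C6 by nitrile homologation, and the C8 (tertiary)/C9 (quaternary) pair by an enantioselective ester-enolate Claisen rearrangement of a trienyl propanoate built from a C6 enynol and vinyl bromide.

Key step: step 9

Remark on numbering: halimane numbering is used in the text (C4 carries CH3 and CO2CH3, C5 is the ring-fusion CH, C10 the sp2 ring-fusion carbon, C9 the quaternary carbon with CH3 and the side chain C11–C15, C8 the CH(CH3) carbon).

Remark on the target: the SMILES is read as (4S,5R,8R,9S); H-5 and the methyl groups on C4, C8 and C9 lie on one face, CO2CH3 and the side chain on the other.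

Assumption: the sense of induction of the (R,R)-controller and the enolate geometry given by Et3N in toluene/hexane in step 3 are assigned by analogy with simple (E)-allylic propanoates; if the antipode forms, the (S,S)-controller is used, if the other enolate geometry forms, i-Pr2NEt in CH2Cl2 is used, and nothing else changes.

**Route**

Step 1
Reactants: 1 (E)-3-methylpent-2-en-4-yn-1-ol; 2 vinyl bromide
Product: 4 (2E,4E)-3-methylhepta-2,4,6-trien-1-ol, via dienylboronate 3 (not isolated)
Conditions: catecholborane (2.2 equiv), THF, 65 °C; then 2 (1 M in THF), Pd(PPh3)4 (3 mol %), 2 M NaOH, 55 °C, sealed vessel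
Reagents that add atoms: vinyl bromide (2), C=CBr
Why: syn-hydroboration of the terminal alkyne puts boron on the terminal carbon and the Suzuki–Miyaura coupling joins the two sp2 carbons with retention, so the new C10=C1 bond should be (E) and the existing trisubstituted alkene keeps its (E)-geometry.

Step 2
Reactants: 4 (2E,4E)-3-methylhepta-2,4,6-trien-1-ol; 5 propanoyl chloride
Product: 6 (2E,4E)-3-methylhepta-2,4,6-trien-1-yl propanoate
Conditions: pyridine, DMAP (cat.), CH2Cl2, 0 °C
Reagents that add atoms: propanoyl chloride (5), CCC(=O)Cl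
Why: acylation of a primary allylic alcohol by an acid chloride (nucleophilic acyl substitution), with pyridine keeping the acid-labile trienyl ester from ionising.

Step 3
Reactants: 6 (2E,4E)-3-methylhepta-2,4,6-trien-1-yl propanoate; 7 (4R,5R)-2-bromo-4,5-diphenyl-1,3-bis{[3,5-bis(trifluoromethyl)phenyl]sulfonyl}-1,3,2-diazaborolidine
Product: 10 (2S,3R,4E)-3-ethenyl-2,3-dimethylhepta-4,6-dienoic acid, via boron enolate 8 (not isolated), via acyloxyborane 9 (not isolated)
Conditions: 7 (1.1 equiv, made beforehand from the commercial (R,R)-bis-sulfonamide and BBr3), Et3N, toluene/hexane, −78 °C, then −20 to 4 °C; aqueous work-up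
Reagents that add atoms: none
Why: enantioselective ester-enolate Claisen rearrangement (Ireland–Claisen type with a chiral boron controller), in which the amine/solvent pair is chosen to give the E(O)-boron enolate (methyl cis to the allyloxy oxygen) and the chair [3,3] transition state places the butadienyl group of the (E)-alkene equatorial, so that enolate and alkene geometry fix the C8/C9 relative configuration, the C2-symmetric controller fixes the absolute one, and bond formation at the trisubstituted terminus creates quaternary C9.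

Step 4
Reactants: 10 (2S,3R,4E)-3-ethenyl-2,3-dimethylhepta-4,6-dienoic acid
Product: 11 (2S,3R,4E)-3-ethenyl-2,3-dimethylhepta-4,6-dien-1-ol
Conditions: LiAlH4, Et2O, 0 °C to rt; Fieser work-up
Reagents that add atoms: none
Why: hydride reduction of the carboxylic acid to the primary alcohol, which leaves the unactivated alkenes and the diene alone and does not enolise the α-centre.

Step 5
Reactants: 11 (2S,3R,4E)-3-ethenyl-2,3-dimethylhepta-4,6-dien-1-ol; 12 iodine
Product: 13 (3E,5R,6S)-5-ethenyl-7-iodo-5,6-dimethylhepta-1,3-diene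
Conditions: PPh3, imidazole, I2, CH2Cl2, 0 °C, dark
Reagents that add atoms: iodine (12), II
Why: Appel-type iodination, an SN2 displacement of the oxyphosphonium group at the primary carbon that touches no stereocentre.

Step 6
Reactants: 13 (3E,5R,6S)-5-ethenyl-7-iodo-5,6-dimethylhepta-1,3-diene; 14 acetonitrile
Product: 16 (4R,5S,6E)-5-ethenyl-4,5-dimethylnona-6,8-dienenitrile, via lithioacetonitrile 15 (not isolated)
Conditions: n-BuLi, MeCN (4 equiv each), THF, −78 °C; then 13, DMPU, −78 to 0 °C
Reagents that add atoms: acetonitrile (14), CC#N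
Why: SN2 alkylation of lithioacetonitrile by the primary iodide adds C6 and C5 in one operation, with excess nucleophile and DMPU offsetting the β-branching and suppressing double alkylation.

Step 7
Reactants: 16 (4R,5S,6E)-5-ethenyl-4,5-dimethylnona-6,8-dienenitrile
Product: 18 (4R,5S,6E)-5-ethenyl-4,5-dimethylnona-6,8-dienal, via aluminio imine 17 (not isolated)
Conditions: i-Bu2AlH (1.2 equiv), CH2Cl2, −78 °C; then aqueous tartaric acid, 0 °C
Reagents that add atoms: water, O
Why: partial reduction of the nitrile by i-Bu2AlH stops at the N-aluminio imine, which is hydrolysed to the aldehyde on work-up (nitrile-to-aldehyde reduction).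

Step 8
Reactants: 18 (4R,5S,6E)-5-ethenyl-4,5-dimethylnona-6,8-dienal; 19 methyl 2-[bis(2,2,2-trifluoroethoxy)phosphoryl]propanoate
Product: 21 methyl (2Z,6R,7S,8E)-7-ethenyl-2,6,7-trimethylundeca-2,8,10-trienoate, via phosphonate anion 20 (not isolated)
Conditions: KN(SiMe3)2, 18-crown-6, THF, −78 °C
Reagents that add atoms: methyl 2-[bis(2,2,2-trifluoroethoxy)phosphoryl]propanoate (19), COC(=O)C(C)P(=O)(OCC(F)(F)F)OCC(F)(F)F
Why: Still–Gennari variant of the Horner–Wadsworth–Emmons olefination, whose electron-poor phosphonate eliminates from the kinetic adduct and should give the (Z)-2-methyl enoate that places CO2CH3 cis to C6 as the cycloaddition requires.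

Step 9
Reactants: 21 methyl (2Z,6R,7S,8E)-7-ethenyl-2,6,7-trimethylundeca-2,8,10-trienoate
Product: 24 methyl (1S,5S,6R,8aR)-5-ethenyl-1,5,6-trimethyl-1,2,3,5,6,7,8,8a-octahydronaphthalene-1-carboxylate, via trans-fused cycloadduct 22 (not isolated), via cis-fused cycloadduct 23 (not isolated)
Conditions: toluene (0.01 M), BHT (cat.), 175 °C, sealed tube; then cooled, concentrated under argon to 0.1 M, RuHCl(CO)(PPh3)3 (5 mol %), 100 °C
Reagents that add atoms: none
Why: a concerted suprafacial [4+2] cycloaddition (thermal intramolecular Diels–Alder reaction of a terminally activated 2,8,10-undecatrienoate, the closest known type) joins the diene C3=C2–C1=C10 and the (Z)-enoate C4=C5 and forms C3–C4 and C5–C10 at once. Ring A closes as the new cyclohexene that contains both new σ-bonds, and ring B closes in the fused six-membered mode through C5–C10 across the chair-like tether C6–C9, helped by the quaternary C9 (Thorpe–Ingold effect). C4 and C5 are set relative to each other by the (Z)-geometry of the dienophile (CO2CH3 cis to C6, CH3 cis to H-5), which the concerted addition transfers unchanged, and C5 is set relative to C8/C9 by the tether chair that keeps the C8 methyl and the C9 vinyl equatorial and the C9 methyl axial, so that the dienophile arm sits equatorial on the face away from the C9 methyl. C10 forms as both epimers (ester exo gives the trans-fused adduct 22, ester endo the cis-fused adduct 23) and is erased in the same flask, where the ruthenium hydride walks the disubstituted C1=C2 alkene of both adducts into the trisubstituted C1=C10 position by reversible Ru–H insertion and β-hydride elimination with removal of H-10 (ruthenium hydride-catalysed positional alkene isomerisation), while further migration to C5=C10 would need a tertiary alkylruthenium next to quaternary C9 and the vinyl group on C9 has no allylic hydrogen. The selectivity the step needs is the π-face with respect to C8/C9: the flipped chair needs the C8 methyl and the C9 vinyl axial and has only its trans-fused channel, because its cis-fused transition states put the diene arm 1,3-diaxial to the C8 methyl or the dienophile arm 1,3-diaxial to the C9 vinyl, whereas the favoured chair can use both channels. The preference should be useful but not complete, the minor face isomer is removed by chromatography of 24, and the vinyl group on C9 cannot reach the diene.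

Step 10
Reactants: 25 but-2-yn-1-ol; 12 iodine
Product: 27 (E)-3-iodobut-2-en-1-ol, via alkenylzirconocene 26 (not isolated)
Conditions: Cp2Zr(H)Cl (2.5 equiv), THF, 50 °C; then I2, 0 °C
Reagents that add atoms: iodine (12), II
Why: hydrozirconation under equilibrating conditions puts zirconium by syn addition on the alkyne carbon that carries the methyl group (the less hindered position, away from the zirconium alkoxide), and iodinolysis with retention should give the (E)-vinyl iodide (hydrozirconation–iodination).

Step 11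
Reactants: 24 methyl (1S,5S,6R,8aR)-5-ethenyl-1,5,6-trimethyl-1,2,3,5,6,7,8,8a-octahydronaphthalene-1-carboxylate; 27 (E)-3-iodobut-2-en-1-ol
Product: 29 methyl (1S,5S,6R,8aR)-5-[(3E)-5-hydroxy-3-methylpent-3-en-1-yl]-1,5,6-trimethyl-1,2,3,5,6,7,8,8a-octahydronaphthalene-1-carboxylate, via B-alkyl-9-BBN adduct 28 (not isolated)
Conditions: 9-BBN dimer, THF, 0 to 40 °C; then 27, PdCl2(dppf) (5 mol %), AsPh3, Cs2CO3, DMF/THF/H2O, rt
Reagents that add atoms: (E)-3-iodobut-2-en-1-ol (27), C/C(I)=C\CO
Why: 9-BBN hydroborates only the monosubstituted vinyl group (boron to terminal C12, the trisubstituted ring alkene and the hindered ester being inert) and the B-alkyl Suzuki–Miyaura coupling proceeds with retention at the vinyl iodide, so the side-chain alkene should be (E).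

Step 12
Reactants: 29 methyl (1S,5S,6R,8aR)-5-[(3E)-5-hydroxy-3-methylpent-3-en-1-yl]-1,5,6-trimethyl-1,2,3,5,6,7,8,8a-octahydronaphthalene-1-carboxylate; 30 acetic formic anhydride
Product: 31 methyl (1S,5S,6R,8aR)-5-[(3E)-5-(formyloxy)-3-methylpent-3-en-1-yl]-1,5,6-trimethyl-1,2,3,5,6,7,8,8a-octahydronaphthalene-1-carboxylate (target)
Conditions: 30 (made beforehand from Ac2O and HCO2H), pyridine, CH2Cl2, 0 °C
Reagents that add atoms: acetic formic anhydride (30), CC(=O)OC=O
Why: formyl transfer from the mixed anhydride to the primary allylic alcohol (acylation at the more electrophilic formyl carbonyl), with the hindered methyl ester left untouched.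

**Compound list**

1 | (E)-3-methylpent-2-en-4-yn-1-ol | C#C/C(C)=C/CO | starting material
2 | vinyl bromide | C=CBr | starting material
3 | 2-{(1E,3E)-5-[(1,3,2-benzodioxaborol-2-yl)oxy]-3-methylpenta-1,3-dien-1-yl}-1,3,2-benzodioxaborole | O(C/C=C(C)/C=C/B1Oc2ccccc2O1)B1Oc2ccccc2O1 | intermediate
4 | (2E,4E)-3-methylhepta-2,4,6-trien-1-ol | C=C/C=C/C(C)=C/CO | intermediate
5 | propanoyl chloride | CCC(=O)Cl | starting material
6 | (2E,4E)-3-methylhepta-2,4,6-trien-1-yl propanoate | CCC(=O)OC/C=C(C)/C=C/C=C | intermediate
7 | (4R,5R)-2-bromo-4,5-diphenyl-1,3-bis{[3,5-bis(trifluoromethyl)phenyl]sulfonyl}-1,3,2-diazaborolidine | BrB1N(S(=O)(=O)c2cc(cc(c2)C(F)(F)F)C(F)(F)F)[C@H](c2ccccc2)[C@@H](c2ccccc2)N1S(=O)(=O)c1cc(cc(c1)C(F)(F)F)C(F)(F)F | starting material (reagent)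
8 | E(O)-boron enolate of 6 bound to the diazaborolidine | C/C=C(\OC/C=C(C)/C=C/C=C)OB1N(S(=O)(=O)c2cc(cc(c2)C(F)(F)F)C(F)(F)F)[C@H](c2ccccc2)[C@@H](c2ccccc2)N1S(=O)(=O)c1cc(cc(c1)C(F)(F)F)C(F)(F)F | intermediate
9 | acyloxyborane of acid 10 with the diazaborolidine | O=C(OB1N(S(=O)(=O)c2cc(cc(c2)C(F)(F)F)C(F)(F)F)[C@H](c2ccccc2)[C@@H](c2ccccc2)N1S(=O)(=O)c1cc(cc(c1)C(F)(F)F)C(F)(F)F)[C@@H](C)[C@](/C=C/C=C)(C)C=C | intermediate
10 | (2S,3R,4E)-3-ethenyl-2,3-dimethylhepta-4,6-dienoic acid | OC(=O)[C@@H](C)[C@](/C=C/C=C)(C)C=C | intermediate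
11 | (2S,3R,4E)-3-ethenyl-2,3-dimethylhepta-4,6-dien-1-ol | OC[C@@H](C)[C@](/C=C/C=C)(C)C=C | intermediate
12 | iodine | II | starting material
13 | (3E,5R,6S)-5-ethenyl-7-iodo-5,6-dimethylhepta-1,3-diene | IC[C@@H](C)[C@](/C=C/C=C)(C)C=C | intermediate
14 | acetonitrile | CC#N | starting material
15 | lithioacetonitrile | [Li]CC#N | intermediate
16 | (4R,5S,6E)-5-ethenyl-4,5-dimethylnona-6,8-dienenitrile | N#CCC[C@@H](C)[C@](/C=C/C=C)(C)C=C | intermediate
17 | N-(diisobutylaluminio)imine of 18 | CC(C)C[Al](CC(C)C)N=CCC[C@@H](C)[C@](/C=C/C=C)(C)C=C | intermediate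
18 | (4R,5S,6E)-5-ethenyl-4,5-dimethylnona-6,8-dienal | O=CCC[C@@H](C)[C@](/C=C/C=C)(C)C=C | intermediate
19 | methyl 2-[bis(2,2,2-trifluoroethoxy)phosphoryl]propanoate | COC(=O)C(C)P(=O)(OCC(F)(F)F)OCC(F)(F)F | starting material
20 | potassium salt of the carbanion of 19 | [K+].COC(=O)[C-](C)P(=O)(OCC(F)(F)F)OCC(F)(F)F | intermediate
21 | methyl (2Z,6R,7S,8E)-7-ethenyl-2,6,7-trimethylundeca-2,8,10-trienoate | COC(=O)/C(C)=C\CC[C@@H](C)[C@](/C=C/C=C)(C)C=C | intermediate
22 | methyl (1S,4aS,5S,6R,8aR)-5-ethenyl-1,5,6-trimethyl-1,2,4a,5,6,7,8,8a-octahydronaphthalene-1-carboxylate (trans-fused cycloadduct) | COC(=O)[C@@]1(C)CC=C[C@H]2[C@H]1CC[C@@H](C)[C@]2(C)C=C | intermediate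
23 | methyl (1S,4aR,5S,6R,8aR)-5-ethenyl-1,5,6-trimethyl-1,2,4a,5,6,7,8,8a-octahydronaphthalene-1-carboxylate (cis-fused cycloadduct) | COC(=O)[C@@]1(C)CC=C[C@@H]2[C@H]1CC[C@@H](C)[C@]2(C)C=C | intermediate
24 | methyl (1S,5S,6R,8aR)-5-ethenyl-1,5,6-trimethyl-1,2,3,5,6,7,8,8a-octahydronaphthalene-1-carboxylate | COC(=O)[C@@]1(C)CCC=C2[C@H]1CC[C@@H](C)[C@]2(C)C=C | intermediate
25 | but-2-yn-1-ol | CC#CCO | starting material
26 | (E)-alkenylzirconocene chloride from 25, zirconium on C3, oxygen zirconated (cyclopentadienyl rings drawn σ-bonded) | C/C(=C\CO[Zr](Cl)(C1C=CC=C1)C1C=CC=C1)[Zr](Cl)(C1C=CC=C1)C1C=CC=C1 | intermediate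
27 | (E)-3-iodobut-2-en-1-ol | C/C(I)=C\CO | intermediate
28 | B-alkyl-9-borabicyclo[3.3.1]nonane adduct of 24 (boron on C12) | COC(=O)[C@@]1(C)CCC=C2[C@H]1CC[C@@H](C)[C@]2(C)CCB1C2CCCC1CCC2 | intermediate
29 | methyl (1S,5S,6R,8aR)-5-[(3E)-5-hydroxy-3-methylpent-3-en-1-yl]-1,5,6-trimethyl-1,2,3,5,6,7,8,8a-octahydronaphthalene-1-carboxylate | COC(=O)[C@@]1(C)CCC=C2[C@H]1CC[C@@H](C)[C@]2(C)CC/C(C)=C/CO | intermediate
30 | acetic formic anhydride | CC(=O)OC=O | starting material (reagent)
31 | methyl (1S,5S,6R,8aR)-5-[(3E)-5-(formyloxy)-3-methylpent-3-en-1-yl]-1,5,6-trimethyl-1,2,3,5,6,7,8,8a-octahydronaphthalene-1-carboxylate | COC(=O)[C@@]1(C)CCC=C2[C@H]1CC[C@@H](C)[C@]2(C)CC/C(C)=C/COC=O | target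

**Step count and risks**

Total step count: 12. Longest linear sequence: 11 (steps 1 to 9, 11 and 12).

Steps most likely to fail:

Step 9. What may go wrong: insufficient π-facial discrimination in the cycloaddition (reaction on the tether chair that carries the C8 methyl axial), slow ring closure at the trisubstituted dienophile that leaves time for diene oligomerisation, and, in the second stage, stalling of the alkene walk at the disubstituted isomers or over-migration into the C5=C10 position with loss of the C5 configuration. Fallback, from 21 to 24: the two events are separated, the cycloaddition being run at the aldehyde oxidation level under catalyst control and the alkene being moved by a stepwise transposition through the epoxide. Reduction of 21 with i-Bu2AlH at −78 °C gives (2Z,6R,7S,8E)-7-ethenyl-2,6,7-trimethylundeca-2,8,10-trien-1-ol F1, and MnO2 in CH2Cl2 gives the (Z)-enal (2Z,6R,7S,8E)-7-ethenyl-2,6,7-trimethylundeca-2,8,10-trienal F2. A triflimide-activated, proline-derived chiral B-(o-tolyl)oxazaborolidine (the enantiomer that reinforces the chair preference) at −78 to −40 °C should then give the bicyclic aldehyde F3 as its ring-fusion epimers. Pinnick oxidation (NaClO2, NaH2PO4, 2-methylbut-2-ene) gives the carboxylic acid F4, and Me3SiCHN2 in MeOH/toluene gives the methyl esters 22 and 23, which are isolated here. mCPBA with NaHCO3 at 0 °C oxidises the ring alkene ahead of the monosubstituted vinyl group and gives the 3,4-epoxide F5. Me3SiOTf with DBU opens it with loss of the tertiary H-10 to the allylic silyl ether F6 (silyl triflate/amidine variant of the epoxide-to-allylic-alcohol isomerisation). K2CO3 in MeOH gives the allylic alcohol F7 and Ac2O/pyridine the allylic acetate F8. Pd(PPh3)4 with Bu3SnH then delivers hydride to the less hindered allyl terminus C2 and should give 24. The epoxide sequence can also be entered directly with thermally made 22 and 23 if only the alkene walk fails.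

Step 3. What may go wrong: ionisation of the trienyl ester by the Lewis-acidic boron before rearrangement, or erosion of enolate-geometry and facial control. Fallback, from 6 back to 10: the classical Ireland–Claisen rearrangement followed by resolution. LiN(i-Pr)2 in THF at −78 °C (kinetic E(O)-enolate) and Me3SiCl give the trimethylsilyl ketene acetal F9, which rearranges on warming to the racemic trimethylsilyl ester F10. Aqueous hydrolysis gives the racemic acid, that is 10 together with its antipode (2R,3S,4E)-3-ethenyl-2,3-dimethylhepta-4,6-dienoic acid F11. Crystallisation with 1-phenylethylamine, whose enantiomer is selected to bring down the (2S,3R)-acid, should separate the 1-phenylethylammonium salt of 10 F12, from which dilute HCl liberates 10.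

Step 6. What may go wrong: slow SN2 displacement at the β-branched primary carbon next to quaternary C9, with E2 elimination by the basic nitrile anion taking over. Fallback, from 11 to 16: the two carbons are added by olefination instead of alkylation, so that steps 5 and 6 are not needed. Dess–Martin periodinane with NaHCO3 in CH2Cl2 at 0 °C oxidises 11 to (2S,3R,4E)-3-ethenyl-2,3-dimethylhepta-4,6-dienal F13. The neutral stabilised ylide (triphenylphosphoranylidene)acetonitrile in toluene at 60 °C, with no base that could epimerise C8, gives (4R,5R,6E)-5-ethenyl-4,5-dimethylnona-2,6,8-trienenitrile F14 as both C2=C3 isomers. Mg turnings in MeOH at 0 °C to rt then reduce only the nitrile-conjugated alkene, leaving the unactivated diene and the vinyl group, and should give 16.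

Further compounds
F1 | step 9 | (2Z,6R,7S,8E)-7-ethenyl-2,6,7-trimethylundeca-2,8,10-trien-1-ol | OC/C(C)=C\CC[C@@H](C)[C@](/C=C/C=C)(C)C=C
F2 | step 9 | (2Z,6R,7S,8E)-7-ethenyl-2,6,7-trimethylundeca-2,8,10-trienal | O=C/C(C)=C\CC[C@@H](C)[C@](/C=C/C=C)(C)C=C
F3 | step 9 | (1S,5S,6R,8aR)-5-ethenyl-1,5,6-trimethyl-1,2,4a,5,6,7,8,8a-octahydronaphthalene-1-carbaldehyde, both C4a epimers | O=C[C@@]1(C)CC=CC2[C@H]1CC[C@@H](C)[C@]2(C)C=C
F4 | step 9 | (1S,5S,6R,8aR)-5-ethenyl-1,5,6-trimethyl-1,2,4a,5,6,7,8,8a-octahydronaphthalene-1-carboxylic acid, both C4a epimers | OC(=O)[C@@]1(C)CC=CC2[C@H]1CC[C@@H](C)[C@]2(C)C=C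
F5 | step 9 | 3,4-epoxide of 22/23, epoxide face and C4a not defined | COC(=O)[C@@]1(C)CC3OC3C2[C@H]1CC[C@@H](C)[C@]2(C)C=C
F6 | step 9 | methyl (1S,5S,6R,8aR)-5-ethenyl-1,5,6-trimethyl-3-(trimethylsilyloxy)-1,2,3,5,6,7,8,8a-octahydronaphthalene-1-carboxylate, C3 not defined | COC(=O)[C@@]1(C)CC(O[Si](C)(C)C)C=C2[C@H]1CC[C@@H](C)[C@]2(C)C=C
F7 | step 9 | methyl (1S,5S,6R,8aR)-5-ethenyl-3-hydroxy-1,5,6-trimethyl-1,2,3,5,6,7,8,8a-octahydronaphthalene-1-carboxylate, C3 not defined | COC(=O)[C@@]1(C)CC(O)C=C2[C@H]1CC[C@@H](C)[C@]2(C)C=C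
F8 | step 9 | methyl (1S,5S,6R,8aR)-3-acetoxy-5-ethenyl-1,5,6-trimethyl-1,2,3,5,6,7,8,8a-octahydronaphthalene-1-carboxylate, C3 not defined | COC(=O)[C@@]1(C)CC(OC(C)=O)C=C2[C@H]1CC[C@@H](C)[C@]2(C)C=C
F9 | step 3 | trimethylsilyl ketene acetal of 6, E(O) geometry | C/C=C(\OC/C=C(C)/C=C/C=C)O[Si](C)(C)C
F10 | step 3 | trimethylsilyl (2S*,3R*,4E)-3-ethenyl-2,3-dimethylhepta-4,6-dienoate, racemic, one enantiomer drawn | C[Si](C)(C)OC(=O)[C@@H](C)[C@](/C=C/C=C)(C)C=C
F11 | step 3 | (2R,3S,4E)-3-ethenyl-2,3-dimethylhepta-4,6-dienoic acid | OC(=O)[C@H](C)[C@@](/C=C/C=C)(C)C=C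
F12 | step 3 | 1-phenylethylammonium (2S,3R,4E)-3-ethenyl-2,3-dimethylhepta-4,6-dienoate, hand of the amine not drawn | CC([NH3+])c1ccccc1.[O-]C(=O)[C@@H](C)[C@](/C=C/C=C)(C)C=C
F13 | step 6 | (2S,3R,4E)-3-ethenyl-2,3-dimethylhepta-4,6-dienal | O=C[C@@H](C)[C@](/C=C/C=C)(C)C=C
F14 | step 6 | (4R,5R,6E)-5-ethenyl-4,5-dimethylnona-2,6,8-trienenitrile, C2=C3 geometry not defined | N#CC=C[C@@H](C)[C@](/C=C/C=C)(C)C=C
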